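The synthesis rests on disconnecting C10–C11 of the 14-membered carbocycle. C10 lies alpha to C9, a carbinol that can be carried as a ketone flanked by the quaternary dioxane carbon C8. C11 is allylic to the E-C12=C13 alkene, so one allyl β-keto ester can store both reactive ends. The precursor is the 16-membered lactone 42 (C11–O–CO–C10H2–C9=O). It already holds the cis-3,6-bridged 1,2-dioxane ring (C5–C8, O–O) and the methylene lactone masked as a bis-silylated 2-methylene-1,4-diol. Palladium(0) expels CO2 and rejoins C10 with C11, so an ester ring closure is converted into the C–C macrocycle in one operation.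

Key step: step 29

Remarks before the steps
- Numbering: C1 (lactone CH), C2, C3=C4(CH3) Z, C5 (O–O), C6, C7, C8 (CH3, O–O), C9 (OAc), C10, C11, C12(CH3)=C13 E, C14 (lactone O–CH), C15(=C17H2), C16 (lactone C=O).
- Structure check: the target is 1S,5S,8R,9S,14S. H1 and H14 are cis (cis-fused lactone), and C4 and C9 are cis on the dioxane. Compounds 42 and 45 as written below have the same arrangement at C1, C5, C8 and C14, so no atom or descriptor had to be changed.
- Control element at C9: in ketone 45 a polar Felkin–Anh attack (anti to the C8–O bond, past the C8 methyl) leads to 9R. The required 9S carbinol lies on the chelate-type face, so step 30 is put under reagent control.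
- Design points around 42:
  - The ring is closed at room temperature from a thioester instead of by thermolysis.
  - The palladium carries a P,N chelate, so no free phosphine meets the O–O bond.
  - Compound 42 is added slowly, so the C10 enolate does not meet unreacted acidic β-keto ester.
  - The O14 silyl ether shields C13.
- Assumption: (R)-2-methylglycidol (22), (tributylstannyl)methanol and S-tert-butyl thioacetate are taken as purchasable.

## Route

### C11–C14 enal (steps 1–3)

Step 1
Reactants: 1 propargyl alcohol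
Product: 3 (E)-3-iodo-2-methylprop-2-en-1-ol, via alkenylalane 2 (not isolated)
Conditions: Me3Al, Cp2ZrCl2 (cat.), CH2Cl2, 0 → 23 °C; then I2, THF, −30 °C
Reagents that add atoms: trimethylaluminium C[Al](C)C; iodine II
Why: Zirconium-catalysed syn-carboalumination (Negishi carboalumination) puts methyl on the internal and aluminium on the terminal alkyne carbon, and iodinolysis with retention fixes the E geometry that becomes C12=C13.

Step 2
Reactants: 3 (E)-3-iodo-2-methylprop-2-en-1-ol
Product: 4 (E)-1-iodo-3-(4-methoxybenzyloxy)-2-methylprop-1-ene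
Conditions: NaH, PMBCl, Bu4NI (cat.), THF–DMF, 0 → 23 °C
Reagents that add atoms: 4-methoxybenzyl chloride COc1ccc(CCl)cc1
Why: Williamson etherification of the primary allylic alkoxide, to which the alkenyl iodide is inert.

Step 3
Reactants: 4 PMB-protected alkenyl iodide
Product: 6 (E)-4-(4-methoxybenzyloxy)-3-methylbut-2-enal (C11–C14), via alkenyllithium 5 (not isolated)
Conditions: t-BuLi (2 equiv), Et2O, −78 °C; then DMF; H2O
Reagents that add atoms: N,N-dimethylformamide CN(C)C=O
Why: Iodine–lithium exchange keeps the alkene geometry, and formylation of the alkenyllithium with DMF should give the E-enal.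

### Alkenyl bromide 21: C1–C4 and C11–C17 (steps 4–13)

Step 4
Reactants: 7 2-butyn-1-ol
Product: 9 (Z)-3-bromobut-2-en-1-ol, via cyclic alkenylaluminate 8 (not isolated)
Conditions: Red-Al, Et2O, 0 → 23 °C; then NBS, THF, −78 °C
Reagents that add atoms: N-bromosuccinimide O=C1CCC(=O)N1Br
Why: Hydroxyl-directed trans-hydroalumination places aluminium on the distal alkyne carbon in a five-membered chelate, so bromination with retention gives the Z-bromoalkene in which C2 and the halogen (the later C5) are cis.

Step 5
Reactants: 9 (Z)-3-bromobut-2-en-1-ol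
Product: 10 (Z)-1,3-dibromobut-2-ene
Conditions: CBr4, PPh3, CH2Cl2, 0 °C
Reagents that add atoms: carbon tetrabromide BrC(Br)(Br)Br
Why: The Appel reaction converts the primary allylic alcohol into the bromide without touching the alkene geometry.

Step 6
Reactants: 10 (Z)-1,3-dibromobut-2-ene
Product: 11 tert-butyl (Z)-5-bromohex-4-enoate
Conditions: t-BuOAc, LDA, THF, −78 °C; then 10, DMPU, −78 → −20 °C
Reagents that add atoms: tert-butyl acetate CC(=O)OC(C)(C)C
Why: SN2 alkylation of the lithium ester enolate at the primary allylic bromide forms C1–C2, while the alkenyl bromide does not react.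

Step 7
Reactants: 11 tert-butyl (Z)-5-bromohex-4-enoate
Product: 12 (Z)-5-bromohex-4-enoic acid
Conditions: TFA, CH2Cl2, 0 → 23 °C
Reagents that add atoms: none
Why: Acidolysis of the tert-butyl ester by loss of isobutene leaves the bromoalkene untouched.

Step 8
Reactants: 12 (Z)-5-bromohex-4-enoic acid; 13 (R)-4-benzyl-2-oxazolidinone
Product: 15 (R)-4-benzyl-3-[(Z)-5-bromohex-4-enoyl]oxazolidin-2-one, via pivalic mixed anhydride 14 (not isolated)
Conditions: PivCl, Et3N, THF, −20 °C; then LiCl, 13, −20 → 23 °C
Reagents that add atoms: none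
Why: N-Acylation through the mixed anhydride works because the oxazolidinone attacks the less hindered carbonyl.

Step 9
Reactants: 15 N-acyl oxazolidinone; 6 C11–C14 enal
Product: 17 syn-aldol imide, (R)-4-benzyl-3-[(2R,3S,4E)-2-((Z)-3-bromobut-2-enyl)-3-hydroxy-6-(4-methoxybenzyloxy)-5-methylhex-4-enoyl]oxazolidin-2-one, via dibutylboron enolate 16 (not isolated)
Conditions: n-Bu2BOTf, Et3N, CH2Cl2, −78 → 0 °C; then 6, −78 → 0 °C; H2O2, MeOH, pH 7 buffer
Reagents that add atoms: none
Why: In the Evans syn aldol the Z-boron enolate reacts through a Zimmerman–Traxler chair on the face away from the benzyl group, so the (R)-auxiliary sets C1 and C14 together in the syn sense (C15–C1–C14–C13 chain) that corresponds to the cis-fused lactone.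

Step 10
Reactants: 17 syn-aldol imide
Product: 18 Weinreb amide, (2R,3S,4E)-2-((Z)-3-bromobut-2-enyl)-3-hydroxy-N-methoxy-6-(4-methoxybenzyloxy)-N,5-dimethylhex-4-enamide
Conditions: MeNH(OMe)·HCl, Me3Al, THF, −20 → 0 °C
Reagents that add atoms: N,O-dimethylhydroxylamine hydrochloride CNOC.Cl
Why: Aluminium amide transamination (Weinreb amide formation), assisted by the free β-hydroxyl, releases the auxiliary without enolising C1.

Step 11
Reactants: 18 Weinreb amide
Product: 19 (3R,4S,5E)-3-((Z)-3-bromobut-2-enyl)-1,4-dihydroxy-7-(4-methoxybenzyloxy)-6-methylhept-5-en-2-one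
Conditions: LiCH2OLi (3 equiv) [from Bu3SnCH2OH, n-BuLi (2 equiv), THF, −78 °C], −78 °C; pH 7 buffer
Reagents that add atoms: (tributylstannyl)methanol OC[Sn](CCCC)(CCCC)CCCC
Why: A hydroxymethyl anion equivalent made by tin–lithium exchange is acylated by the Weinreb amide to install C16; the chelated tetrahedral intermediate blocks over-addition and enolisation at C1, and the alkenyl bromide exchanges too slowly with this stabilised organolithium at −78 °C.

Step 12
Reactants: 19 dihydroxy ketone
Product: 20 bis-TBS ether of 19 (O14 and O16 silylated)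
Conditions: TBSOTf, 2,6-lutidine, CH2Cl2, −78 → 0 °C
Reagents that add atoms: tert-butyldimethylsilyl triflate CC(C)(C)[Si](C)(C)OS(=O)(=O)C(F)(F)F
Why: Silyl triflate with lutidine silylates both hydroxyls, and the base is too weak to form a silyl enol ether or to epimerise C1.

Step 13
Reactants: 20 bis-silyloxy ketone
Product: 21 alkenyl bromide (C1–C4 and C11–C17; 1S,14S,3Z,12E; C15=C17H2; O14 and O16 as TBS ethers, O11 as PMB ether)
Conditions: Ph3PCH3Br, KHMDS, THF, 0 °C
Reagents that add atoms: methyltriphenylphosphonium bromide C[P+](c1ccccc1)(c1ccccc1)c1ccccc1.[Br-]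
Why: Wittig methylenation installs C17; the unhindered ylide adds to the ketone faster than it deprotonates C1, so the stereocentre and the β-silyloxy group should survive.

### Epoxy aldehyde 27: C5–C9 (steps 14–16)

Step 14
Reactants: 22 (R)-2-methylglycidol
Product: 23 (S)-2-methylglycidyl tosylate
Conditions: TsCl, Et3N, DMAP (cat.), CH2Cl2, 0 °C
Reagents that add atoms: 4-toluenesulfonyl chloride Cc1ccc(S(=O)(=O)Cl)cc1
Why: O-Sulfonylation breaks no bond at the quaternary carbon, and the descriptor changes only because of CIP priorities.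

Step 15
Reactants: 23 (S)-2-methylglycidyl tosylate
Product: 25 (S)-2-(but-3-en-1-yl)-2-methyloxirane, via hydroxy tosylate 24 (not isolated)
Conditions: allylMgBr, CuI (cat.), THF, −40 °C; then aq. NaOH, 23 °C
Reagents that add atoms: allylmagnesium bromide C=CC[Mg]Br
Why: Copper-catalysed Grignard opening occurs at the free epoxide CH2 (the neopentyl-type tosylate is slower), and 3-exo-tet closure of the tertiary alkoxide onto CH2OTs rebuilds an epoxide, so the quaternary centre (C8) is carried over unchanged.

Step 16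
Reactants: 25 epoxy alkene
Product: 27 (S)-3-(2-methyloxiran-2-yl)propanal (C5–C9), via secondary ozonide 26 (not isolated)
Conditions: O3, CH2Cl2, −78 °C; then Me2S
Reagents that add atoms: ozone [O-][O+]=O
Why: Ozonolysis with reductive work-up cleaves the only alkene and leaves the epoxide intact.

### Protected hydroperoxide 29 (step 17)

Step 17
Reactants: 28 2,3-dimethylbut-2-ene
Product: 29 2-methoxyprop-2-yl hydroperoxide
Conditions: O3, MeOH–CH2Cl2, −78 °C
Reagents that add atoms: ozone [O-][O+]=O; methanol CO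
Why: In ozonolysis in methanol the carbonyl oxide (Criegee intermediate) is trapped by the solvent, which gives a mono-protected form of hydrogen peroxide.

### Fragment union, dioxane and β-keto lactone (steps 18–28)

Step 18
Reactants: 21 alkenyl bromide; 27 epoxy aldehyde
Product: 31 allylic alcohol (both C5 epimers; 3Z; (8S)-epoxide intact), via alkenyllithium 30 (not isolated)
Conditions: t-BuLi (2 equiv), Et2O, −78 °C; then 27; H2O
Reagents that add atoms: none
Why: Bromine–lithium exchange with retention and 1,2-addition to the aldehyde form C4–C5 with the Z alkene in place; the epoxide is not attacked at −78 °C, and the C5 epimers are converged in steps 19 and 20.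

Step 19
Reactants: 31 allylic alcohol (C5 epimers)
Product: 32 (Z)-enone (C5 ketone)
Conditions: DMP, pyridine, CH2Cl2, 0 °C
Reagents that add atoms: none
Why: Buffered Dess–Martin oxidation is neutral enough for the epoxide and does not isomerise the Z-enone.

Step 20
Reactants: 32 (Z)-enone
Product: 33 (5S)-allylic alcohol
Conditions: (R)-Me-CBS (0.3 equiv), catecholborane, toluene, −78 °C
Reagents that add atoms: none
Why: In the Corey–Bakshi–Shibata reduction the α-methyl alkenyl group acts as the large and C6H2 as the small substituent, so the (R)-catalyst should give 5S; catecholborane at −78 °C neither hydroborates the alkenes nor opens the epoxide.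

Step 21
Reactants: 33 (5S)-allylic alcohol
Product: 34 (5R)-allylic chloride
Conditions: PPh3, Cl3CC(O)CCl3, CH2Cl2, −30 → 0 °C
Reagents that add atoms: hexachloroacetone O=C(C(Cl)(Cl)Cl)C(Cl)(Cl)Cl
Why: Appel-type chlorination with PPh3 and hexachloroacetone turns secondary allylic alcohols into unrearranged chlorides by SN2 displacement of the oxyphosphonium ion, which inverts C5.

Step 22
Reactants: 34 (5R)-allylic chloride; 29 2-methoxyprop-2-yl hydroperoxide
Product: 35 (5S)-allylic 2-methoxyprop-2-yl peroxide
Conditions: CsOH·H2O, DMF, 0 °C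
Reagents that add atoms: none
Why: SN2 alkylation of a hydroperoxide anion (a strong α-effect nucleophile but a weak base) causes the second inversion and gives 5S, and the isolable chloride should not ionise under these conditions as a sulfonate would.

Step 23
Reactants: 35 (5S)-peroxyketal
Product: 37 (5S,8R)-1,2-dioxane carbinol (C9H2OH on C8; C4 and C9 cis), via C5 hydroperoxide 36 (not isolated)
Conditions: AcOH–THF–H2O, 23 °C; then CSA (cat.), CH2Cl2, 0 °C
Reagents that add atoms: none
Why: Mild hydrolysis frees the hydroperoxide, which opens the protonated epoxide by acid-catalysed 6-exo-tet attack at the tertiary carbon; this is favoured over 7-endo by both ring size and charge, and backside attack inverts C8 to R.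

Step 24
Reactants: 37 dioxane carbinol
Product: 38 dioxane aldehyde (C9HO on quaternary C8)
Conditions: DMP, pyridine, CH2Cl2, 0 → 23 °C
Reagents that add atoms: none
Why: Dess–Martin oxidation of the primary alcohol under neutral conditions gives an aldehyde with no α-hydrogen, which is therefore configurationally safe.

Step 25
Reactants: 38 dioxane aldehyde
Product: 39 β-hydroxy S-tert-butyl thioester (C9 epimers)
Conditions: AcSt-Bu, LDA, THF, −78 °C; then 38; AcOH, −78 °C
Reagents that add atoms: S-tert-butyl thioacetate CC(=O)SC(C)(C)C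
Why: Acetate aldol addition to a non-enolisable aldehyde adds C10 and the acyl carbon; the C9 epimers are merged in step 26, and the cold acidic quench keeps the β-peroxy alkoxide from fragmenting and the C5–H from being attacked.

Step 26
Reactants: 39 β-hydroxy thioester
Product: 40 β-keto S-tert-butyl thioester (C9 ketone)
Conditions: DMP, pyridine, CH2Cl2, 0 → 23 °C
Reagents that add atoms: none
Why: Dess–Martin oxidation of the hindered secondary alcohol gives the 1,3-dicarbonyl without base.

Step 27
Reactants: 40 β-keto thioester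
Product: 41 seco compound with free C11 allylic alcohol
Conditions: DDQ, CH2Cl2–pH 7 buffer, 0 °C
Reagents that add atoms: none
Why: Oxidative PMB cleavage is neutral and orthogonal to the silyl ethers, the thioester and the peroxide.

Step 28
Reactants: 41 hydroxy β-keto thioester
Product: 42 16-membered allyl β-keto lactone (1S,5S,8R,14S,3Z,12E)
Conditions: AgOCOCF3, Na2HPO4, THF, slow addition to 1 mM, 23 °C, dark
Reagents that add atoms: none
Why: In this thioester macrolactonisation by thiophilic silver(I) activation, β-keto thioesters transfer their acyl group (probably through the acylketene) to alcohols at room temperature, so the unhindered primary allylic alcohol closes the 16-membered ring without heating the peroxide.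

### Key step and endgame (steps 29–33)

Step 29
Reactants: 42 16-membered allyl β-keto lactone
Product: 45 14-membered C9 ketone with dioxane bridge and masked lactone, via allylpalladium carboxylate 43 (not isolated), via allylpalladium enolate 44 (not isolated)
Conditions: Pd2(dba)3 (5 mol %), (S)-t-Bu-PHOX (12.5 mol %, used only as a P,N chelate), toluene, 35 °C, slow addition of 42 (final 0.5 mM)
Reagents that add atoms: none
Why: Proposed new method: Pd(0) adds oxidatively to the C11–O allylic ester bond of 42 to give the zwitterionic π-allylpalladium β-keto carboxylate 43, loss of CO2 unveils the C10 enolate 44 regiospecifically because C8 is quaternary, and C10 recombines with the allyl terminus C11. The closest known reaction types are the decarboxylative allylic alkylation of allyl β-keto esters and the π-allyl macrocyclisation of stabilised enolates, whereas the contraction of a macrocyclic β-keto lactone that carries a peroxide has not been shown. The 14-membered ring closes by attack at the distal allyl terminus, so the alkene stays endocyclic, while attack at C13 would give a 12-membered ring with an exocyclic isopropenyl group. No stereocentre is formed and C1, C5, C8 and C14 are not touched. The step needs C11 over C13 and retention of the E alkene: C11 is primary whereas C13 is secondary and shielded by the O14 silyl ether, and fast collapse of the tight ion pair in toluene leaves little time for π–σ–π isomerisation. No external base and no free phosphine are present and slow addition keeps 42 and the zwitterion dilute, which protects the C5–H and O–O bonds and suppresses proton transfer from unreacted β-keto ester.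

Step 30
Reactants: 45 14-membered C9 ketone
Product: 46 (9S)-alcohol
Conditions: (R)-Me-CBS (1 equiv), BH3·SMe2 (pre-complexed), toluene, −30 °C; MeOH
Reagents that add atoms: none
Why: In this Corey–Bakshi–Shibata reduction the quaternary C8 is the large and C10H2 the small substituent, so the (R)-catalyst should deliver 9S under reagent control against the Felkin–Anh bias; pre-complexed borane reduces the ketone faster than it hydroborates, and dialkyl peroxides tolerate it.

Step 31
Reactants: 46 (9S)-alcohol
Product: 47 (9S)-acetate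
Conditions: Ac2O, DMAP, pyridine, CH2Cl2, 23 °C
Reagents that add atoms: acetic anhydride CC(=O)OC(C)=O
Why: DMAP-catalysed acylation of the hindered secondary alcohol uses an amine medium too weak to abstract the C5–H.

Step 32
Reactants: 47 (9S)-acetate
Product: 48 2-methylene-1,4-diol (free O14–H and O16–H)
Conditions: HF·pyridine, pyridine, THF, 0 → 23 °C
Reagents that add atoms: none
Why: Desilylation with a slightly acidic buffered fluoride source avoids the Kornblum–DeLaMare cleavage at C5–H that a basic fluoride could start, and it spares the acetate.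

Step 33
Reactants: 48 2-methylene-1,4-diol
Product: 51 denticulatolide, via hydroxy enal 49 (not isolated), via lactol 50 (not isolated)
Conditions: TEMPO (cat.), PhI(OAc)2, CH2Cl2, 23 °C
Reagents that add atoms: none
Why: In this oxoammonium-mediated oxidative lactonisation of a 1,4-diol the primary allylic alcohol is oxidised first, the enal is captured by O14–H as the five-membered lactol, and a second oxidation gives the α-methylene-γ-butyrolactone with the cis fusion fixed by C1 and C14.

## Compound list

1 | propargyl alcohol | C#CCO | starting material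
2 | alkenylalane from carboalumination | C/C(CO[Al](C)C)=C\[Al](C)C | intermediate
3 | (E)-3-iodo-2-methylprop-2-en-1-ol | C/C(CO)=C\I | intermediate
4 | (E)-1-iodo-3-(4-methoxybenzyloxy)-2-methylprop-1-ene | C/C(COCc1ccc(OC)cc1)=C\I | intermediate
5 | alkenyllithium from 4 | C/C(COCc1ccc(OC)cc1)=C\[Li] | intermediate
6 | (E)-4-(4-methoxybenzyloxy)-3-methylbut-2-enal | C/C(COCc1ccc(OC)cc1)=C\C=O | intermediate
7 | 2-butyn-1-ol | CC#CCO | starting material
8 | cyclic alkenylaluminate (sodium salt) | CC1=CCO[Al-]1(OCCOC)OCCOC.[Na+] | intermediate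
9 | (Z)-3-bromobut-2-en-1-ol | C/C(Br)=C/CO | intermediate
10 | (Z)-1,3-dibromobut-2-ene | C/C(Br)=C/CBr | intermediate
11 | tert-butyl (Z)-5-bromohex-4-enoate | C/C(Br)=C/CCC(=O)OC(C)(C)C | intermediate
12 | (Z)-5-bromohex-4-enoic acid | C/C(Br)=C/CCC(=O)O | intermediate
13 | (R)-4-benzyl-2-oxazolidinone | O=C1N[C@H](Cc2ccccc2)CO1 | starting material
14 | pivalic mixed anhydride of 12 | C/C(Br)=C/CCC(=O)OC(=O)C(C)(C)C | intermediate
15 | (R)-4-benzyl-3-[(Z)-5-bromohex-4-enoyl]oxazolidin-2-one | O=C1N(C(=O)CC/C=C(/C)Br)[C@H](Cc2ccccc2)CO1 | intermediate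
16 | (Z)-dibutylboron enolate of 15 | O=C1N(/C(OB(CCCC)CCCC)=C/C/C=C(/C)Br)[C@H](Cc2ccccc2)CO1 | intermediate
17 | syn-aldol imide (2R,3S) | O=C1N(C(=O)[C@H](C/C=C(/C)Br)[C@@H](O)/C=C(\C)COCc2ccc(OC)cc2)[C@H](Cc2ccccc2)CO1 | intermediate
18 | Weinreb amide (2R,3S) | CON(C)C(=O)[C@H](C/C=C(/C)Br)[C@@H](O)/C=C(\C)COCc1ccc(OC)cc1 | intermediate
19 | dihydroxy ketone (3R,4S) | OCC(=O)[C@H](C/C=C(/C)Br)[C@@H](O)/C=C(\C)COCc1ccc(OC)cc1 | intermediate
20 | bis-TBS ketone | CC(C)(C)[Si](C)(C)OCC(=O)[C@H](C/C=C(/C)Br)[C@@H](O[Si](C)(C)C(C)(C)C)/C=C(\C)COCc1ccc(OC)cc1 | intermediate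
21 | alkenyl bromide (1S,14S,3Z,12E) | C=C(CO[Si](C)(C)C(C)(C)C)[C@H](C/C=C(/C)Br)[C@@H](O[Si](C)(C)C(C)(C)C)/C=C(\C)COCc1ccc(OC)cc1 | intermediate
22 | (R)-2-methylglycidol | C1O[C@]1(C)CO | starting material
23 | (S)-2-methylglycidyl tosylate | C1O[C@]1(C)COS(=O)(=O)c2ccc(C)cc2 | intermediate
24 | hydroxy tosylate from epoxide opening | C=CCC[C@](C)(O)COS(=O)(=O)c1ccc(C)cc1 | intermediate
25 | (S)-2-(but-3-en-1-yl)-2-methyloxirane | C1O[C@@]1(C)CCC=C | intermediate
26 | secondary ozonide of 25 | C1OC(CC[C@@]2(C)CO2)OO1 | intermediate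
27 | (S)-3-(2-methyloxiran-2-yl)propanal | O=CCC[C@@]1(C)CO1 | intermediate
28 | 2,3-dimethylbut-2-ene | CC(C)=C(C)C | starting material
29 | 2-methoxyprop-2-yl hydroperoxide | COC(C)(C)OO | intermediate
30 | alkenyllithium from 21 | C=C(CO[Si](C)(C)C(C)(C)C)[C@H](C/C=C(/C)[Li])[C@@H](O[Si](C)(C)C(C)(C)C)/C=C(\C)COCc1ccc(OC)cc1 | intermediate
31 | allylic alcohol, C5 epimers | C=C(CO[Si](C)(C)C(C)(C)C)[C@H](C/C=C(/C)C(O)CC[C@@]1(C)CO1)[C@@H](O[Si](C)(C)C(C)(C)C)/C=C(\C)COCc2ccc(OC)cc2 | intermediate
32 | (Z)-enone | C=C(CO[Si](C)(C)C(C)(C)C)[C@H](C/C=C(/C)C(=O)CC[C@@]1(C)CO1)[C@@H](O[Si](C)(C)C(C)(C)C)/C=C(\C)COCc2ccc(OC)cc2 | intermediate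
33 | (5S)-allylic alcohol | C=C(CO[Si](C)(C)C(C)(C)C)[C@H](C/C=C(/C)[C@@H](O)CC[C@@]1(C)CO1)[C@@H](O[Si](C)(C)C(C)(C)C)/C=C(\C)COCc2ccc(OC)cc2 | intermediate
34 | (5R)-allylic chloride | C=C(CO[Si](C)(C)C(C)(C)C)[C@H](C/C=C(/C)[C@H](Cl)CC[C@@]1(C)CO1)[C@@H](O[Si](C)(C)C(C)(C)C)/C=C(\C)COCc2ccc(OC)cc2 | intermediate
35 | (5S)-2-methoxyprop-2-yl peroxide | C=C(CO[Si](C)(C)C(C)(C)C)[C@H](C/C=C(/C)[C@@H](OOC(C)(C)OC)CC[C@@]1(C)CO1)[C@@H](O[Si](C)(C)C(C)(C)C)/C=C(\C)COCc2ccc(OC)cc2 | intermediate
36 | (5S)-hydroperoxide | C=C(CO[Si](C)(C)C(C)(C)C)[C@H](C/C=C(/C)[C@@H](OO)CC[C@@]1(C)CO1)[C@@H](O[Si](C)(C)C(C)(C)C)/C=C(\C)COCc2ccc(OC)cc2 | intermediate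
37 | (5S,8R)-dioxane carbinol | C=C(CO[Si](C)(C)C(C)(C)C)[C@H](C/C=C(/C)[C@@H]1CC[C@](C)(CO)OO1)[C@@H](O[Si](C)(C)C(C)(C)C)/C=C(\C)COCc2ccc(OC)cc2 | intermediate
38 | dioxane aldehyde | C=C(CO[Si](C)(C)C(C)(C)C)[C@H](C/C=C(/C)[C@@H]1CC[C@](C)(C=O)OO1)[C@@H](O[Si](C)(C)C(C)(C)C)/C=C(\C)COCc2ccc(OC)cc2 | intermediate
39 | β-hydroxy thioester, C9 epimers | C=C(CO[Si](C)(C)C(C)(C)C)[C@H](C/C=C(/C)[C@@H]1CC[C@](C)(C(O)CC(=O)SC(C)(C)C)OO1)[C@@H](O[Si](C)(C)C(C)(C)C)/C=C(\C)COCc2ccc(OC)cc2 | intermediate
40 | β-keto thioester | C=C(CO[Si](C)(C)C(C)(C)C)[C@H](C/C=C(/C)[C@@H]1CC[C@](C)(C(=O)CC(=O)SC(C)(C)C)OO1)[C@@H](O[Si](C)(C)C(C)(C)C)/C=C(\C)COCc2ccc(OC)cc2 | intermediate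
41 | hydroxy β-keto thioester (free C11–OH) | C=C(CO[Si](C)(C)C(C)(C)C)[C@H](C/C=C(/C)[C@@H]1CC[C@](C)(C(=O)CC(=O)SC(C)(C)C)OO1)[C@@H](O[Si](C)(C)C(C)(C)C)/C=C(\C)CO | intermediate
42 | 16-membered allyl β-keto lactone | C=C(CO[Si](C)(C)C(C)(C)C)[C@H]1[C@@H](O[Si](C)(C)C(C)(C)C)/C=C(\C)COC(=O)CC(=O)[C@@]2(C)CC[C@H](OO2)/C(C)=C\C1 | intermediate
43 | allylpalladium β-keto carboxylate (drawn η1, ligand omitted) | C=C(CO[Si](C)(C)C(C)(C)C)[C@H](C/C=C(/C)[C@@H]1CC[C@](C)(C(=O)CC(=O)[O-])OO1)[C@@H](O[Si](C)(C)C(C)(C)C)/C=C(\C)C[Pd+] | intermediate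
44 | allylpalladium C10 enolate (drawn η1, ligand omitted) | C=C(CO[Si](C)(C)C(C)(C)C)[C@H](C/C=C(/C)[C@@H]1CC[C@](C)(C([O-])=C)OO1)[C@@H](O[Si](C)(C)C(C)(C)C)/C=C(\C)C[Pd+] | intermediate
45 | 14-membered C9 ketone | C=C(CO[Si](C)(C)C(C)(C)C)[C@H]1[C@@H](O[Si](C)(C)C(C)(C)C)/C=C(\C)CCC(=O)[C@@]2(C)CC[C@H](OO2)/C(C)=C\C1 | intermediate
46 | (9S)-alcohol | C=C(CO[Si](C)(C)C(C)(C)C)[C@H]1[C@@H](O[Si](C)(C)C(C)(C)C)/C=C(\C)CC[C@H](O)[C@@]2(C)CC[C@H](OO2)/C(C)=C\C1 | intermediate
47 | (9S)-acetate | C=C(CO[Si](C)(C)C(C)(C)C)[C@H]1[C@@H](O[Si](C)(C)C(C)(C)C)/C=C(\C)CC[C@H](OC(C)=O)[C@@]2(C)CC[C@H](OO2)/C(C)=C\C1 | intermediate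
48 | 2-methylene-1,4-diol | C=C(CO)[C@H]1[C@@H](O)/C=C(\C)CC[C@H](OC(C)=O)[C@@]2(C)CC[C@H](OO2)/C(C)=C\C1 | intermediate
49 | hydroxy enal | C=C(C=O)[C@H]1[C@@H](O)/C=C(\C)CC[C@H](OC(C)=O)[C@@]2(C)CC[C@H](OO2)/C(C)=C\C1 | intermediate
50 | lactol | C=C1C(O)O[C@H]2/C=C(\C)CC[C@H](OC(C)=O)[C@@]3(C)CC[C@H](OO3)/C(C)=C\C[C@@H]12 | intermediate
51 | denticulatolide | C=C1C(=O)O[C@H]2/C=C(\C)CC[C@H](OC(C)=O)[C@@]3(C)CC[C@H](OO3)/C(C)=C\C[C@@H]12 | target

## Step count and risks

Total step count: 33.
Longest linear sequence: 26 steps (steps 4–13 and 18–33, from 2-butyn-1-ol).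

Steps most likely to fail

1. Step 29 (labelled step).
- What may go wrong:
  - protonation of the C10 enolate, together with β-hydride loss from the allyl unit;
  - attack of the enolate or of palladium on the O–O bond;
  - fragmentation of the α-peroxy enolate;
  - oligomerisation;
  - erosion of the E geometry.
- Fallback (known chemistry, from 41, back at 45): the C11 alcohol of 41 is acylated with methyl chloroformate and pyridine to the allylic methyl carbonate F1. Under Pd(0)/dppe at high dilution the carbonate ionises, and the liberated methoxide deprotonates the β-keto thioester. The stabilised C10 enolate then attacks C11 and gives the 14-membered 2-acyl thioester F2 (π-allyl macrocyclisation of a stabilised enolate). Silver(I)-assisted hydrolysis in wet THF gives the β-keto acid F3, which decarboxylates on gentle warming to 45.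

2. Step 22.
- What may go wrong: partial ionisation or SN2′ attack at the allylic centre, with loss of configuration at C5 or transposition of the peroxide, and base-induced decay of the product peroxide.
- Fallback (roles of the two carbons exchanged, from 34, back at 37): the epoxide of 34 is opened first at C8, with inversion, by ethereal hydrogen peroxide and catalytic phosphomolybdic acid. This gives the tertiary β-hydroxy hydroperoxide F4. Caesium carbonate in DMF at 0 °C then closes the dioxane by intramolecular 6-exo-tet displacement of the chloride. The ring size excludes SN2′ attack, and this displacement inverts C5 to S.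

3. Step 28.
- What may go wrong: dimerisation or oligomerisation instead of ring closure, or decay of the activated acyl species before the alcohol reaches it.
- Fallback (ring closed at C9–C10 instead of at the ester, from 38, back at 42): DDQ removes the PMB group of 38 to give the hydroxy aldehyde F5, and acetic anhydride with pyridine gives the C11 acetate F6. KHMDS at −78 °C under high dilution induces macroaldolisation of the acetate enolate onto the non-enolisable C9 aldehyde, which gives the 16-membered β-hydroxy lactone F7. Dess–Martin oxidation then delivers 42.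

Further compounds
F1 | step 29 | allylic methyl carbonate of 41 | C=C(CO[Si](C)(C)C(C)(C)C)[C@H](C/C=C(/C)[C@@H]1CC[C@](C)(C(=O)CC(=O)SC(C)(C)C)OO1)[C@@H](O[Si](C)(C)C(C)(C)C)/C=C(\C)COC(=O)OC
F2 | step 29 | 14-membered ketone with C10 thioester (C10 epimers) | C=C(CO[Si](C)(C)C(C)(C)C)[C@H]1[C@@H](O[Si](C)(C)C(C)(C)C)/C=C(\C)CC(C(=O)SC(C)(C)C)C(=O)[C@@]2(C)CC[C@H](OO2)/C(C)=C\C1
F3 | step 29 | 14-membered β-keto acid (C10 epimers) | C=C(CO[Si](C)(C)C(C)(C)C)[C@H]1[C@@H](O[Si](C)(C)C(C)(C)C)/C=C(\C)CC(C(=O)O)C(=O)[C@@]2(C)CC[C@H](OO2)/C(C)=C\C1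
F4 | step 22 | (5R)-chloride with (8R)-hydroperoxide and C9 carbinol | C=C(CO[Si](C)(C)C(C)(C)C)[C@H](C/C=C(/C)[C@H](Cl)CC[C@](C)(CO)OO)[C@@H](O[Si](C)(C)C(C)(C)C)/C=C(\C)COCc1ccc(OC)cc1
F5 | step 28 | hydroxy aldehyde (free C11–OH) | C=C(CO[Si](C)(C)C(C)(C)C)[C@H](C/C=C(/C)[C@@H]1CC[C@](C)(C=O)OO1)[C@@H](O[Si](C)(C)C(C)(C)C)/C=C(\C)CO
F6 | step 28 | C11 acetate aldehyde | C=C(CO[Si](C)(C)C(C)(C)C)[C@H](C/C=C(/C)[C@@H]1CC[C@](C)(C=O)OO1)[C@@H](O[Si](C)(C)C(C)(C)C)/C=C(\C)COC(C)=O
F7 | step 28 | 16-membered β-hydroxy lactone (C9 epimers) | C=C(CO[Si](C)(C)C(C)(C)C)[C@H]1[C@@H](O[Si](C)(C)C(C)(C)C)/C=C(\C)COC(=O)CC(O)[C@@]2(C)CC[C@H](OO2)/C(C)=C\C1
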